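**Plan**

Ring labels: ring A = benzo ring of the benzofuran, ring B = 4-oxygenated phenyl on C2, ring C = 2,4-dioxygenated phenyl of the C3 ketone, ring D = 2,4-dioxygenated phenyl of the chain ketone.
Retrosynthesis: the five O–benzyl bonds are cut first, then C2–H and C3–H (dihydrobenzofuran back to benzofuran), then O1–C2, C3–C(=O) and C(=O)–ring C in one operation, then the ring A–alkyne bond, and last the Cα–Cβ bond of the dihydrochalcone chain.
Enabling feature: the array O1–C2(ring B)–C3–C(=O)–ring C on the furan ring fused to ring A; O1 is a phenol oxygen, C2 and C3 are alkyne carbons, the ketone carbon is CO and ring C comes from an aryl iodide.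
Forward: the chain ring D–CO–CH2CH2–ring A is joined first (aldol condensation, C=C hydrogenation), ring B is attached through the alkyne, and the furan ring, the only ring made, closes in the carbonylative annulation.
Stereochemistry: C2 (S) from ligand-controlled hydride delivery by a chiral copper hydride to the benzofuran enone; C3 (S) by equilibration to the trans isomer; neutral hydrogenolysis then frees the five phenols.

Key step: step 6

Remark: the side-chain ketone is masked as a silyl enol ether before the copper hydride step, because ligated CuH reduces aryl alkyl ketones at the carbonyl carbon.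
Remark: the hand of the bisphosphine cannot be predicted for this substrate class; (R)-DTBM-SEGPHOS is written, and its antipode is taken if the first configurational assignment of the reduction product shows the 2R series.
Remark: 4-hydroxy-3-iodobenzaldehyde, 1-(benzyloxy)-4-ethynylbenzene and 4-iodoresorcinol are taken as commercial.

**Route**

Step 1
Reactants: 1 2,4-dihydroxyacetophenone
Product: 2 1-[2,4-bis(benzyloxy)phenyl]ethanone
Conditions: BnBr (2.4 equiv), K2CO3 (3 equiv), DMF, 80 °C
Reagents that add atoms: benzyl bromide, BrCc1ccccc1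
Why: Williamson etherification, in which K2CO3 in warm DMF deprotonates both phenols, including the hydrogen-bonded 2-hydroxyl, and benzyl bromide alkylates them on oxygen.

Step 2
Reactants: 2 1-[2,4-bis(benzyloxy)phenyl]ethanone, 3 4-hydroxy-3-iodobenzaldehyde
Product: 4 (E)-1-[2,4-bis(benzyloxy)phenyl]-3-(4-hydroxy-3-iodophenyl)prop-2-en-1-one
Conditions: KOH (aq. 50 %, excess), EtOH/THF, rt to 50 °C; then 1 M HCl
Reagents that add atoms: none
Why: Claisen–Schmidt aldol condensation, in which the methyl ketone enolate adds to the aldehyde (present as its phenoxide, hence excess base and a long reaction time) and E1cB loss of water gives the conjugated E enone, the aryl iodide and benzyl ethers being inert to aqueous base.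

Step 3
Reactants: 4 the iodo hydroxy chalcone
Product: 5 1-[2,4-bis(benzyloxy)phenyl]-3-(4-hydroxy-3-iodophenyl)propan-1-one
Conditions: H2 (1–3 bar), RhCl(PPh3)3 (5 mol %), THF/t-BuOH (1:1), 40 °C
Reagents that add atoms: none
Why: Homogeneous hydrogenation with RhCl(PPh3)3 saturates the enone C=C by alkene coordination and hydride insertion, and this catalyst neither hydrogenolyses benzyl ethers or the aryl–iodine bond nor reduces the ketone.

Step 4
Reactants: 5 the iodophenol dihydrochalcone, 6 1-(benzyloxy)-4-ethynylbenzene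
Product: 7 1-[2,4-bis(benzyloxy)phenyl]-3-[3-{[4-(benzyloxy)phenyl]ethynyl}-4-hydroxyphenyl]propan-1-one
Conditions: PdCl2(PPh3)2 (2 mol %), CuI (4 mol %), Et3N (3 equiv), THF, rt, degassed
Reagents that add atoms: none
Why: Sonogashira coupling at the C–I bond of the ortho-iodophenol (oxidative addition, transmetalation of the copper acetylide, reductive elimination), run at room temperature so that the weakly acidic p-alkylphenol does not yet add to the new alkyne.

Step 5
Reactants: 8 4-iodoresorcinol
Product: 9 2,4-bis(benzyloxy)-1-iodobenzene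
Conditions: BnBr (2.3 equiv), K2CO3 (3 equiv), DMF, rt to 50 °C
Reagents that add atoms: benzyl bromide, BrCc1ccccc1
Why: Williamson etherification of both phenols under mild carbonate conditions that leave the aryl iodide untouched.

Step 6
Reactants: 7 the 2-(arylethynyl)phenol, 9 2,4-bis(benzyloxy)-1-iodobenzene, 10 carbon monoxide
Product: 11 1-[2,4-bis(benzyloxy)phenyl]-3-{2-[4-(benzyloxy)phenyl]-3-[2,4-bis(benzyloxy)benzoyl]-1-benzofuran-5-yl}propan-1-one
Conditions: Pd(PPh3)4 (5 mol %), KOAc (5 equiv), CO (1 atm), MeCN, 45–60 °C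
Reagents that add atoms: none
Why: Zerovalent palladium adds oxidatively to the C–I bond of 9 and CO inserts to give an aroyl divalent palladium iodide, which coordinates the alkyne of 7. The phenol oxygen, assisted by acetate, attacks the activated alkyne anti to palladium at the carbon bearing ring B; this 5-endo-dig oxypalladation closes the furan ring (O1–C2) and leaves a 3-benzofuranyl aroyl palladium species, whose reductive elimination makes the C3–C(=O) bond and returns zerovalent palladium. The closest known reaction type is the palladium-catalysed carbonylative cyclisation of 2-alkynylphenols with aryl iodides under CO, which gives 2-substituted 3-aroylbenzofurans. No stereocentre is formed, and the ring size is fixed because the only alternative, 4-exo attack at the inner alkyne carbon, is strained. The step needs acyl transfer to win over direct aryl transfer, proton-terminated cycloisomerisation and O-aroylation of the phenol; the electron-rich aryl group of 9 migrates quickly to CO, the CO atmosphere keeps palladium as the acyl complex, and the weak base KOAc with the weakly acidic p-alkylphenol keeps uncatalysed cyclisation slow. The saturated keto chain and the benzyl ethers take no part.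

Step 7
Reactants: 11 the pentabenzyl 2-aryl-3-aroylbenzofuran
Product: 12 {2-[4-(benzyloxy)phenyl]-5-[(2Z)-3-[2,4-bis(benzyloxy)phenyl]-3-{[tert-butyl(dimethyl)silyl]oxy}prop-2-en-1-yl]-1-benzofuran-3-yl}[2,4-bis(benzyloxy)phenyl]methanone
Conditions: TBSOTf (1.3 equiv), Et3N (2.5 equiv), CH2Cl2, 0 °C
Reagents that add atoms: tert-butyldimethylsilyl trifluoromethanesulfonate, CC(C)(C)[Si](C)(C)OS(=O)(=O)C(F)(F)F
Why: Soft enolisation with a silyl triflate and an amine, in which only the side-chain ketone has α-hydrogens (the C3 ketone lies between two sp2 carbons), so a single Z silyl enol ether should form and shield this ketone from 1,2-reduction in step 8.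

Step 8
Reactants: 12 the benzofuran silyl enol ether
Product: 15 1-[2,4-bis(benzyloxy)phenyl]-3-{(2S,3S)-2-[4-(benzyloxy)phenyl]-3-[2,4-bis(benzyloxy)benzoyl]-2,3-dihydro-1-benzofuran-5-yl}propan-1-one, via bis(enol silane) 13 (not isolated), via cis-(2S,3R) ketone 14 (not isolated)
Conditions: Cu(OAc)2 (5 mol %), (R)-DTBM-SEGPHOS (5.5 mol %), (EtO)2MeSiH (4 equiv), toluene, 25–40 °C; then 1 M HCl, THF, 0 °C to rt; then DBU (0.2 equiv), CH2Cl2, rt
Reagents that add atoms: none
Why: Proposed new method: ligated CuH (monovalent copper) is expected to deliver hydride to C2, the β-carbon of the cyclic β-aryloxy enone that the weakly aromatic 3-aroylbenzofuran represents, and σ-bond metathesis of the resulting copper enolate with the silane gives enol silane 13 and returns CuH, the closest known reaction type being the CuH-catalysed asymmetric 1,4-reduction of β,β-disubstituted enones and of 2-substituted chromones; the ligand controls the face of hydride delivery and so sets C2 (S requires hydride on the face from which O1, the ipso carbon of ring B and C3 run clockwise), while C3 is set under thermodynamic control, because hydrolysis protonates C3 to a mixture that may be rich in the cis ketone 14 and DBU equilibrates it through the enolate to the trans isomer with aryl and aroyl groups anti, ring opening by loss of O1 being the reverse of a 5-endo-trig closure and therefore slow.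

Step 9
Reactants: 15 the (2S,3S)-trans pentabenzyl dihydrobenzofuran
Product: 16 1-(2,4-dihydroxyphenyl)-3-[(2S,3S)-3-(2,4-dihydroxybenzoyl)-2-(4-hydroxyphenyl)-2,3-dihydro-1-benzofuran-5-yl]propan-1-one
Conditions: H2 (1 atm), Pd/C (10 wt %), EtOAc/THF (1:1), rt, stopped at the calculated uptake
Reagents that add atoms: none
Why: Hydrogenolysis of the five aryl benzyl ethers on palladium under neutral conditions, where the secondary, hindered ring C2–O1 bond and the deactivated 2-hydroxyaryl ketones should react much more slowly and neither acid nor base is present to disturb C2 or C3.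

**Compound list**

1 | 2,4-dihydroxyacetophenone | CC(=O)c1ccc(O)cc1O | starting material
2 | 1-[2,4-bis(benzyloxy)phenyl]ethanone | CC(=O)c1ccc(OCc2ccccc2)cc1OCc1ccccc1 | intermediate
3 | 4-hydroxy-3-iodobenzaldehyde | O=Cc1ccc(O)c(I)c1 | starting material
4 | (E)-1-[2,4-bis(benzyloxy)phenyl]-3-(4-hydroxy-3-iodophenyl)prop-2-en-1-one | O=C(/C=C/c1ccc(O)c(I)c1)c1ccc(OCc2ccccc2)cc1OCc1ccccc1 | intermediate
5 | 1-[2,4-bis(benzyloxy)phenyl]-3-(4-hydroxy-3-iodophenyl)propan-1-one | O=C(CCc1ccc(O)c(I)c1)c1ccc(OCc2ccccc2)cc1OCc1ccccc1 | intermediate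
6 | 1-(benzyloxy)-4-ethynylbenzene | C#Cc1ccc(OCc2ccccc2)cc1 | starting material
7 | 1-[2,4-bis(benzyloxy)phenyl]-3-[3-{[4-(benzyloxy)phenyl]ethynyl}-4-hydroxyphenyl]propan-1-one | O=C(CCc1ccc(O)c(C#Cc2ccc(OCc3ccccc3)cc2)c1)c1ccc(OCc2ccccc2)cc1OCc1ccccc1 | intermediate
8 | 4-iodoresorcinol (4-iodobenzene-1,3-diol) | Oc1ccc(I)c(O)c1 | starting material
9 | 2,4-bis(benzyloxy)-1-iodobenzene | Ic1ccc(OCc2ccccc2)cc1OCc1ccccc1 | intermediate
10 | carbon monoxide | [C-]#[O+] | starting material
11 | 1-[2,4-bis(benzyloxy)phenyl]-3-{2-[4-(benzyloxy)phenyl]-3-[2,4-bis(benzyloxy)benzoyl]-1-benzofuran-5-yl}propan-1-one | O=C(CCc1ccc2oc(-c3ccc(OCc4ccccc4)cc3)c(C(=O)c3ccc(OCc4ccccc4)cc3OCc3ccccc3)c2c1)c1ccc(OCc2ccccc2)cc1OCc1ccccc1 | intermediate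
12 | {2-[4-(benzyloxy)phenyl]-5-[(2Z)-3-[2,4-bis(benzyloxy)phenyl]-3-{[tert-butyl(dimethyl)silyl]oxy}prop-2-en-1-yl]-1-benzofuran-3-yl}[2,4-bis(benzyloxy)phenyl]methanone | CC(C)(C)[Si](C)(C)O/C(=C\Cc1ccc2oc(-c3ccc(OCc4ccccc4)cc3)c(C(=O)c3ccc(OCc4ccccc4)cc3OCc3ccccc3)c2c1)c1ccc(OCc2ccccc2)cc1OCc1ccccc1 | intermediate
13 | (2R)-2-[4-(benzyloxy)phenyl]-3-{[2,4-bis(benzyloxy)phenyl][(diethoxymethylsilyl)oxy]methylidene}-5-[(2Z)-3-[2,4-bis(benzyloxy)phenyl]-3-{[tert-butyl(dimethyl)silyl]oxy}prop-2-en-1-yl]-2,3-dihydro-1-benzofuran (C2 has the spatial arrangement of 2S in 15, the descriptor changes only because C3 is trigonal; exocyclic C=C geometry left open) | CC(C)(C)[Si](C)(C)O/C(=C\Cc1ccc2c(c1)C(=C(O[Si](C)(OCC)OCC)c1ccc(OCc3ccccc3)cc1OCc1ccccc1)[C@@H](c1ccc(OCc3ccccc3)cc1)O2)c1ccc(OCc2ccccc2)cc1OCc1ccccc1 | intermediate (not isolated)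
14 | 1-[2,4-bis(benzyloxy)phenyl]-3-{(2S,3R)-2-[4-(benzyloxy)phenyl]-3-[2,4-bis(benzyloxy)benzoyl]-2,3-dihydro-1-benzofuran-5-yl}propan-1-one (cis) | O=C(CCc1ccc2c(c1)[C@@H](C(=O)c1ccc(OCc3ccccc3)cc1OCc1ccccc1)[C@@H](c1ccc(OCc3ccccc3)cc1)O2)c1ccc(OCc2ccccc2)cc1OCc1ccccc1 | intermediate (not isolated)
15 | 1-[2,4-bis(benzyloxy)phenyl]-3-{(2S,3S)-2-[4-(benzyloxy)phenyl]-3-[2,4-bis(benzyloxy)benzoyl]-2,3-dihydro-1-benzofuran-5-yl}propan-1-one (trans) | O=C(CCc1ccc2c(c1)[C@H](C(=O)c1ccc(OCc3ccccc3)cc1OCc1ccccc1)[C@@H](c1ccc(OCc3ccccc3)cc1)O2)c1ccc(OCc2ccccc2)cc1OCc1ccccc1 | intermediate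
16 | 1-(2,4-dihydroxyphenyl)-3-[(2S,3S)-3-(2,4-dihydroxybenzoyl)-2-(4-hydroxyphenyl)-2,3-dihydro-1-benzofuran-5-yl]propan-1-one (CNP0136359.1) | O=C(CCc1ccc2c(c1)[C@H](C(=O)c1ccc(O)cc1O)[C@@H](c1ccc(O)cc1)O2)c1ccc(O)cc1O | target

**Count**

Total step count: 9.
Longest linear sequence: 8 steps (steps 1, 2, 3, 4, 6, 7, 8, 9); step 5 is the side branch to the aryl iodide.

**Steps most likely to fail**

1. Step 8 (the new method). Hydride may fail to reach the hindered, donor-substituted C2, may add to the C3 carbonyl carbon instead, or may be delivered with poor facial selectivity. The fallback sets out from 11 (step 7 is then not needed) and comes back at 15. The C2=C3 bond is hydrogenated with a cationic iridium catalyst carrying a chiral pyridine–phosphinite ligand L, [Ir(cod)L][B(3,5-(CF3)2C6H3)4], under H2 (50–100 bar) in CH2Cl2 at 40–60 °C. Enantioselective hydrogenation of the furan C2=C3 bond of benzofurans is known for this catalyst class, which does not reduce aryl ketones or cleave benzyl ethers. Syn addition of H2 should give the cis ketone 14 directly, and DBU (0.2 equiv) in CH2Cl2 then equilibrates C3 to give 15. If the enantiomeric purity is insufficient, 15 is brought to a single enantiomer by preparative chromatography on a chiral stationary phase. No compound outside the list is made (F0).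

2. Step 6. The aryl group may be transferred to C3 without CO uptake, the phenol may cyclise with proton termination, or the aroyl palladium species may acylate the phenol oxygen. The fallback sets out from 7 and 9 and comes back at 11; ring closure and acylation are separated. I2 and NaHCO3 in MeCN at rt should convert 7 by 5-endo-dig iodocyclisation into 1-[2,4-bis(benzyloxy)phenyl]-3-{2-[4-(benzyloxy)phenyl]-3-iodo-1-benzofuran-5-yl}propan-1-one F1. Iodide 9 is converted by iodine–magnesium exchange (i-PrMgCl·LiCl, THF, −20 °C), B(OiPr)3 and aqueous HCl into [2,4-bis(benzyloxy)phenyl]boronic acid F2. Carbonylative Suzuki–Miyaura coupling of F1 with F2 (PdCl2(PPh3)2, K2CO3, CO 1 atm, anisole, 80 °C) then forms the C3–C(=O) and C(=O)–ring C bonds and should give 11.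

3. Step 9. Hydrogenolysis may go on to cleave the benzylic C2–O1 bond of the dihydrofuran ring or to reduce an aryl ketone. The fallback sets out from 11 and comes back at 16; the benzyl ethers are removed while the furan ring is still aromatic, and silyl groups carry the phenols through the reduction. H2 and Pd/C in THF/EtOAc should give the pentaphenol 1-(2,4-dihydroxyphenyl)-3-[3-(2,4-dihydroxybenzoyl)-2-(4-hydroxyphenyl)-1-benzofuran-5-yl]propan-1-one F3. TBSOTf (8 equiv) and Et3N in CH2Cl2 silylate the five phenols and the enol of the side-chain ketone to the hexasilyl benzofuran F4. The copper hydride reduction of step 8 gives the C3 enol silane F5. Work-up at pH 7 hydrolyses only the alkoxysilyl enol ether, giving the cis ketone F6, and DBU (0.1 equiv, dry CH2Cl2) equilibrates it to the trans (2S,3S) ketone F7. Et3N·3HF in THF/MeCN removes the six silyl groups under weakly acidic conditions, in which no phenoxide of ring B can open the ring, and should give 16.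

**Further compounds**

F0 | step 8 | none | none
F1 | step 6 | 1-[2,4-bis(benzyloxy)phenyl]-3-{2-[4-(benzyloxy)phenyl]-3-iodo-1-benzofuran-5-yl}propan-1-one | O=C(CCc1ccc2oc(-c3ccc(OCc4ccccc4)cc3)c(I)c2c1)c1ccc(OCc2ccccc2)cc1OCc1ccccc1
F2 | step 6 | [2,4-bis(benzyloxy)phenyl]boronic acid | OB(O)c1ccc(OCc2ccccc2)cc1OCc1ccccc1
F3 | step 9 | 1-(2,4-dihydroxyphenyl)-3-[3-(2,4-dihydroxybenzoyl)-2-(4-hydroxyphenyl)-1-benzofuran-5-yl]propan-1-one | O=C(CCc1ccc2oc(-c3ccc(O)cc3)c(C(=O)c3ccc(O)cc3O)c2c1)c1ccc(O)cc1O
F4 | step 9 | hexasilyl benzofuran: the five aryl tert-butyldimethylsilyl ethers of F3 carrying the (Z)-tert-butyldimethylsilyl enol ether of the side-chain ketone | CC(C)(C)[Si](C)(C)O/C(=C\Cc1ccc2oc(-c3ccc(O[Si](C)(C)C(C)(C)C)cc3)c(C(=O)c3ccc(O[Si](C)(C)C(C)(C)C)cc3O[Si](C)(C)C(C)(C)C)c2c1)c1ccc(O[Si](C)(C)C(C)(C)C)cc1O[Si](C)(C)C(C)(C)C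
F5 | step 9 | C3 enol silane of the silyl series: (2R by CIP, same spatial arrangement as 2S in F7) 2,3-dihydrobenzofuran with the exocyclic diethoxymethylsilyl enol ether at C3, five aryl silyl ethers and the side-chain (Z)-silyl enol ether | CC(C)(C)[Si](C)(C)O/C(=C\Cc1ccc2c(c1)C(=C(O[Si](C)(OCC)OCC)c1ccc(O[Si](C)(C)C(C)(C)C)cc1O[Si](C)(C)C(C)(C)C)[C@@H](c1ccc(O[Si](C)(C)C(C)(C)C)cc1)O2)c1ccc(O[Si](C)(C)C(C)(C)C)cc1O[Si](C)(C)C(C)(C)C
F6 | step 9 | cis (2S,3R) 3-aroyl-2-aryl-2,3-dihydrobenzofuran with five aryl silyl ethers and the side-chain (Z)-silyl enol ether | CC(C)(C)[Si](C)(C)O/C(=C\Cc1ccc2c(c1)[C@@H](C(=O)c1ccc(O[Si](C)(C)C(C)(C)C)cc1O[Si](C)(C)C(C)(C)C)[C@@H](c1ccc(O[Si](C)(C)C(C)(C)C)cc1)O2)c1ccc(O[Si](C)(C)C(C)(C)C)cc1O[Si](C)(C)C(C)(C)C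
F7 | step 9 | trans (2S,3S) 3-aroyl-2-aryl-2,3-dihydrobenzofuran with five aryl silyl ethers and the side-chain (Z)-silyl enol ether | CC(C)(C)[Si](C)(C)O/C(=C\Cc1ccc2c(c1)[C@H](C(=O)c1ccc(O[Si](C)(C)C(C)(C)C)cc1O[Si](C)(C)C(C)(C)C)[C@@H](c1ccc(O[Si](C)(C)C(C)(C)C)cc1)O2)c1ccc(O[Si](C)(C)C(C)(C)C)cc1O[Si](C)(C)C(C)(C)C
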